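**Retrosynthetic overview** (ring numbering: C1 acetoxy carbinol, C2=C3(Me) E, C6 bearing CMe2OAc, C8=C9(Me) Z, C10, C11, C12–C13(Me) oxirane, C14)
1. Feature used: the ring bond C10–C11 of the 14-membered carbocycle joins C10, allylic to the Z C8=C9 alkene and able to carry a phenylsulfonyl group, to C11, the methylene on oxirane carbon C12, so that C11–C12–C13(Me) is the skeleton of a 2,3-epoxy alcohol.
2. 27 ⇒ diol 26 ⇒ bis-silyl ether 25 ⇒ macrocyclic sulfone 24 ⇒ (C10–C11, intramolecular sulfone alkylation) acyclic epoxy iodide 23.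
3. 23 ⇒ epoxy alcohol 22 (Sharpless) ⇒ E allylic alcohol 21 ⇒ β-keto ester 18 (enol phosphate, cuprate) ⇒ enal 12 + Chan's diene 15 (asymmetric vinylogous aldol sets C1).
4. 12 ⇒ keto aldehyde 4 (Z olefination at the C8 aldehyde, E olefination at the C3 ketone, sulfinate at C10) ⇒ ozonolysis of silylated (R)-α-terpineol, which supplies C6.
5. Ring order: oxirane first (step 15), 14-membered carbocycle second and last (step 17).

Key step: step 17

Remarks on the chemistry:
- Assumption: the Ti(OiPr)4/(R)-BINOL catalyst is taken to add Chan's diene to the face of enal 12 that gives the R carbinol at C1, the sense it shows with aromatic and conjugated aldehydes. This would be checked on 17 by Mosher ester analysis, and (S)-BINOL used if the sense were opposite.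
- Phosphonates 5 and 7 are catalogue reagents and are treated as starting materials.
- TES = triethylsilyl, TBS = tert-butyldimethylsilyl.

**Step 1**
Reactants: 1 (R)-α-terpineol
Product: 2 triethyl({2-[(1R)-4-methylcyclohex-3-en-1-yl]propan-2-yl}oxy)silane
Conditions: TESOTf, 2,6-lutidine, CH2Cl2, 0 °C
Reagents that add atoms: triethylsilyl trifluoromethanesulfonate, CC[Si](CC)(CC)OS(=O)(=O)C(F)(F)F
Why: Silyl ether formation with a silyl triflate and a hindered pyridine base is fast even at a tertiary carbinol, leaves the ring alkene and the stereocentre untouched, and keeps the alcohol from closing onto the aldehyde made in step 2.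

**Step 2**
Reactants: 2 triethyl({2-[(1R)-4-methylcyclohex-3-en-1-yl]propan-2-yl}oxy)silane
Product: 4 (3R)-6-oxo-3-[2-(triethylsilyloxy)propan-2-yl]heptanal, via ozonide 3 (not isolated)
Conditions: O3, CH2Cl2, −78 °C; then PPh3, −78 °C to rt
Reagents that add atoms: ozone, [O-][O+]=O
Why: Ozonolysis (Criegee cleavage) of the only alkene and reduction of the ozonide by PPh3 should give the methyl ketone (future C3) and the aldehyde (future C8), while C6, β to the aldehyde and γ to the ketone, cannot epimerise.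

**Step 3**
Reactants: 4 (3R)-6-oxo-3-[2-(triethylsilyloxy)propan-2-yl]heptanal; 5 ethyl 2-[bis(2,2,2-trifluoroethoxy)phosphoryl]propanoate
Product: 6 ethyl (2Z,5R)-2-methyl-8-oxo-5-[2-(triethylsilyloxy)propan-2-yl]non-2-enoate
Conditions: 5, KN(SiMe3)2, 18-crown-6, THF, −78 °C
Reagents that add atoms: none
Why: In this Still–Gennari variant of the Horner–Wadsworth–Emmons olefination the potassium anion of the bis(trifluoroethyl) phosphonate adds to the aldehyde at −78 °C far faster than to the methyl ketone, and its adduct collapses before it equilibrates, which should give the Z trisubstituted enoate (C8=C9).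

**Step 4**
Reactants: 6 ethyl (2Z,5R)-2-methyl-8-oxo-5-[2-(triethylsilyloxy)propan-2-yl]non-2-enoate; 7 diethyl {2-[methoxy(methyl)amino]-2-oxoethyl}phosphonate
Product: 8 ethyl (2Z,5R,8E)-10-[methoxy(methyl)amino]-2,8-dimethyl-10-oxo-5-[2-(triethylsilyloxy)propan-2-yl]deca-2,8-dienoate
Conditions: 7 (slight excess over base), NaH, THF, 0 to 45 °C; chromatographic removal of the minor 8Z isomer
Reagents that add atoms: none
Why: Horner–Wadsworth–Emmons olefination of the methyl ketone should favour the E enamide (C2=C3, larger chain trans to the carbonyl group), the amide end is chosen so that the two carbonyl ends can be told apart in step 5, and keeping the phosphonate in excess over NaH leaves no base strong enough to enolise the ketone onto the enoate.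

**Step 5**
Reactants: 8 ethyl (2Z,5R,8E)-10-[methoxy(methyl)amino]-2,8-dimethyl-10-oxo-5-[2-(triethylsilyloxy)propan-2-yl]deca-2,8-dienoate
Product: 9 (2E,6R,8Z)-10-hydroxy-3,9-dimethyl-6-[2-(triethylsilyloxy)propan-2-yl]deca-2,8-dienal
Conditions: iBu2AlH (4 equiv), CH2Cl2, −78 °C; MeOH quench at −78 °C, then aq. KNaC4H4O6
Reagents that add atoms: none
Why: iBu2AlH reduces the conjugated ester in the 1,2-sense to the allylic alcohol while the Weinreb amide is held as its chelated aluminium hemiaminal and releases the enal only on hydrolysis, so one operation should give the C10 alcohol and the C1 aldehyde.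

**Step 6**
Reactants: 9 (2E,6R,8Z)-10-hydroxy-3,9-dimethyl-6-[2-(triethylsilyloxy)propan-2-yl]deca-2,8-dienal
Product: 10 (2E,6R,8Z)-10-chloro-3,9-dimethyl-6-[2-(triethylsilyloxy)propan-2-yl]deca-2,8-dienal
Conditions: NCS, Me2S, CH2Cl2, −20 to 0 °C
Reagents that add atoms: N-chlorosuccinimide, O=C1CCC(=O)N1Cl
Why: In the Corey–Kim halogenation the alkoxysulfonium salt of the allylic alcohol is displaced by chloride at the primary carbon without added base, so the enal, the silyl ether and the Z geometry should survive.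

**Step 7**
Reactants: 10 (2E,6R,8Z)-10-chloro-3,9-dimethyl-6-[2-(triethylsilyloxy)propan-2-yl]deca-2,8-dienal; 11 sodium benzenesulfinate (PhSO2Na)
Product: 12 (2E,6R,8Z)-3,9-dimethyl-10-(phenylsulfonyl)-6-[2-(triethylsilyloxy)propan-2-yl]deca-2,8-dienal
Conditions: PhSO2Na, Bu4NI (cat.), DMF, rt
Reagents that add atoms: none
Why: SN2 S-alkylation of the sulfinate by the primary allylic chloride should give the allyl phenyl sulfone with the Z alkene unchanged, the β,β-disubstituted enal being a poor and reversible acceptor for sulfinate.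

**Step 8**
Reactants: 13 methyl acetoacetate
Product: 14 methyl 3-(trimethylsilyloxy)but-2-enoate
Conditions: Me3SiCl, Et3N, hexane, rt
Reagents that add atoms: chlorotrimethylsilane, C[Si](C)(C)Cl
Why: O-Silylation of the enol of the β-keto ester under amine base (silyl enol ether formation).

**Step 9**
Reactants: 14 methyl 3-(trimethylsilyloxy)but-2-enoate
Product: 15 1-methoxy-1,3-bis(trimethylsilyloxy)buta-1,3-diene (Chan's diene)
Conditions: LiN(iPr)2, THF, −78 °C; Me3SiCl
Reagents that add atoms: chlorotrimethylsilane, C[Si](C)(C)Cl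
Why: Vinylogous deprotonation of the γ-methyl group and O-silylation of the dienolate give the bis(silyl) dienol ether.

**Step 10**
Reactants: 12 (2E,6R,8Z)-3,9-dimethyl-10-(phenylsulfonyl)-6-[2-(triethylsilyloxy)propan-2-yl]deca-2,8-dienal; 15 1-methoxy-1,3-bis(trimethylsilyloxy)buta-1,3-diene
Product: 17 methyl (5R,6E,10R,12Z)-5-hydroxy-7,13-dimethyl-3-oxo-14-(phenylsulfonyl)-10-[2-(triethylsilyloxy)propan-2-yl]tetradeca-6,12-dienoate, via bis-silyl aldol adduct 16 (not isolated)
Conditions: Ti(OiPr)4 (8 mol%), (R)-BINOL (8 mol%), 4 Å MS, THF, −78 °C to rt; then pyridinium p-toluenesulfonate, MeOH, 0 °C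
Reagents that add atoms: none
Why: In this catalytic asymmetric vinylogous Mukaiyama aldol addition the aldehyde bound to the tetravalent titanium BINOLate is attacked by the terminal carbon of the diene, the (R)-BINOL ligand shielding one face so that C1 should form R under catalyst control (the remote C6 centre has no say), and mild methanolysis removes both trimethylsilyl groups but not the tertiary TES ether.

**Step 11**
Reactants: 17 methyl (5R,6E,10R,12Z)-5-hydroxy-7,13-dimethyl-3-oxo-14-(phenylsulfonyl)-10-[2-(triethylsilyloxy)propan-2-yl]tetradeca-6,12-dienoate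
Product: 18 methyl (5R,6E,10R,12Z)-5-(tert-butyldimethylsilyloxy)-7,13-dimethyl-3-oxo-14-(phenylsulfonyl)-10-[2-(triethylsilyloxy)propan-2-yl]tetradeca-6,12-dienoate
Conditions: TBSCl, imidazole, DMF, 0 °C to rt
Reagents that add atoms: tert-butyldimethylsilyl chloride, CC(C)(C)[Si](C)(C)Cl
Why: Silyl ether formation at the secondary allylic alcohol under imidazole is mild enough to avoid β-elimination of the aldol and does not silylate the β-keto ester enol.

**Step 12**
Reactants: 18 methyl (5R,6E,10R,12Z)-5-(tert-butyldimethylsilyloxy)-7,13-dimethyl-3-oxo-14-(phenylsulfonyl)-10-[2-(triethylsilyloxy)propan-2-yl]tetradeca-6,12-dienoate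
Product: 19 methyl (2Z,5R,6E,10R,12Z)-5-(tert-butyldimethylsilyloxy)-3-(diethoxyphosphoryloxy)-7,13-dimethyl-14-(phenylsulfonyl)-10-[2-(triethylsilyloxy)propan-2-yl]tetradeca-2,6,12-trienoate
Conditions: NaH (1.05 equiv), Et2O, 0 °C; ClP(O)(OEt)2, 0 °C to rt
Reagents that add atoms: diethyl chlorophosphate, CCOP(=O)(Cl)OCC
Why: The chelated sodium enolate of the β-keto ester, the only C–H acid that one equivalent of NaH reaches, is O-phosphorylated to the Z enol phosphate (first half of the Weiler trisubstituted-alkene synthesis).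

**Step 13**
Reactants: 19 methyl (2Z,5R,6E,10R,12Z)-5-(tert-butyldimethylsilyloxy)-3-(diethoxyphosphoryloxy)-7,13-dimethyl-14-(phenylsulfonyl)-10-[2-(triethylsilyloxy)propan-2-yl]tetradeca-2,6,12-trienoate
Product: 20 methyl (2E,5R,6E,10R,12Z)-5-(tert-butyldimethylsilyloxy)-3,7,13-trimethyl-14-(phenylsulfonyl)-10-[2-(triethylsilyloxy)propan-2-yl]tetradeca-2,6,12-trienoate
Conditions: Me2CuLi (from MeLi and CuI), Et2O, −78 to −45 °C
Reagents that add atoms: lithium dimethylcuprate, [Li+].C[Cu-]C
Why: Addition–elimination of the Gilman cuprate on the β-phosphoryloxy enoate replaces phosphate by methyl with retention (Weiler coupling), which should give the E β-methyl enoate (C12=C13), while at this temperature the allyl sulfone and the silyl ethers are not attacked.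

**Step 14**
Reactants: 20 methyl (2E,5R,6E,10R,12Z)-5-(tert-butyldimethylsilyloxy)-3,7,13-trimethyl-14-(phenylsulfonyl)-10-[2-(triethylsilyloxy)propan-2-yl]tetradeca-2,6,12-trienoate
Product: 21 (2E,5R,6E,10R,12Z)-5-(tert-butyldimethylsilyloxy)-3,7,13-trimethyl-14-(phenylsulfonyl)-10-[2-(triethylsilyloxy)propan-2-yl]tetradeca-2,6,12-trien-1-ol
Conditions: iBu2AlH (2.5 equiv), CH2Cl2, −78 °C; aq. KNaC4H4O6
Reagents that add atoms: none
Why: 1,2-Reduction of the conjugated ester by iBu2AlH gives the primary allylic alcohol (C11) and leaves the sulfone and silyl ethers alone.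

**Step 15**
Reactants: 21 (2E,5R,6E,10R,12Z)-5-(tert-butyldimethylsilyloxy)-3,7,13-trimethyl-14-(phenylsulfonyl)-10-[2-(triethylsilyloxy)propan-2-yl]tetradeca-2,6,12-trien-1-ol
Product: 22 {(2R,3R)-3-[(2R,3E,7R,9Z)-2-(tert-butyldimethylsilyloxy)-4,10-dimethyl-11-(phenylsulfonyl)-7-[2-(triethylsilyloxy)propan-2-yl]undeca-3,9-dien-1-yl]-3-methyloxiran-2-yl}methanol
Conditions: Ti(OiPr)4 (10 mol%), D-(−)-diethyl tartrate (12 mol%), tBuOOH, 4 Å MS, CH2Cl2, −20 °C
Reagents that add atoms: tert-butyl hydroperoxide, CC(C)(C)OO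
Why: In the Katsuki–Sharpless asymmetric epoxidation only the alkene of the free allylic alcohol is held on titanium, and D-(−)-diethyl tartrate, the mirror image of the ligand that converts geraniol into its (2S,3S)-epoxide, should deliver oxygen to the face that gives the (12R,13R)-oxirane under reagent control.

**Step 16**
Reactants: 22 {(2R,3R)-3-[(2R,3E,7R,9Z)-2-(tert-butyldimethylsilyloxy)-4,10-dimethyl-11-(phenylsulfonyl)-7-[2-(triethylsilyloxy)propan-2-yl]undeca-3,9-dien-1-yl]-3-methyloxiran-2-yl}methanol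
Product: 23 (2S,3R)-3-[(2R,3E,7R,9Z)-2-(tert-butyldimethylsilyloxy)-4,10-dimethyl-11-(phenylsulfonyl)-7-[2-(triethylsilyloxy)propan-2-yl]undeca-3,9-dien-1-yl]-2-(iodomethyl)-3-methyloxirane
Conditions: PPh3, I2, imidazole, CH2Cl2, 0 °C, dark; used at once
Reagents that add atoms: iodine, II
Why: In this Appel-type iodination iodide displaces the oxyphosphonium group at the primary carbon C11 under buffered conditions that leave the neighbouring oxirane closed, and the C12 descriptor becomes S only because CH2I outranks C13.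

**Step 17**
Reactants: 23 (2S,3R)-3-[(2R,3E,7R,9Z)-2-(tert-butyldimethylsilyloxy)-4,10-dimethyl-11-(phenylsulfonyl)-7-[2-(triethylsilyloxy)propan-2-yl]undeca-3,9-dien-1-yl]-2-(iodomethyl)-3-methyloxirane
Product: 24 (1R,2E,6R,8Z,12R,13R)-1-(tert-butyldimethylsilyloxy)-12,13-epoxy-3,9,13-trimethyl-10-(phenylsulfonyl)-6-[2-(triethylsilyloxy)propan-2-yl]cyclotetradeca-2,8-diene (both C10 epimers)
Conditions: LiN(SiMe3)2 (1.05 equiv) added to 23 in THF (about 0.002 M), −78 °C, then slowly to 0 °C
Reagents that add atoms: none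
Why: LiN(SiMe3)2 removes a C10 proton, by far the most acidic C–H of 23, and the sulfonyl-stabilised allyl anion displaces iodide at the primary carbon C11 in an SN2 step that forms C10–C11. The closest known reaction types are the macrocyclisation of isoprenoid chains by intramolecular alkylation of sulfonyl-stabilised allyl carbanions with allylic halides and the C-alkylation of sulfonyl carbanions by 2,3-epoxy alkyl halides at the halide carbon. The 14-membered ring closes in the exo-tet mode, helped by the two trisubstituted alkenes and the oxirane, which limit the chain conformations, and by high dilution, which suppresses dimerisation. No stereocentre is set under control: C10 forms as a mixture that is erased in step 18, and C1, C6, C12 and C13 are not touched (C12 is R again only because CH2I has become CH2C). The step needs alkylation at C10 and not at C8, which the charge localised next to sulfur secures and which also keeps the Z geometry of C8=C9, and attack at iodide and not at the trisubstituted oxirane, which the primary C–I bond secures. It also needs no second deprotonation at C10, which would open the oxirane to a cyclopropane, and this is secured by adding only 1.05 equiv of base to the substrate at low temperature.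

**Step 18**
Reactants: 24 (1R,2E,6R,8Z,12R,13R)-1-(tert-butyldimethylsilyloxy)-12,13-epoxy-3,9,13-trimethyl-10-(phenylsulfonyl)-6-[2-(triethylsilyloxy)propan-2-yl]cyclotetradeca-2,8-diene
Product: 25 (1R,2E,6R,8Z,12R,13R)-1-(tert-butyldimethylsilyloxy)-12,13-epoxy-3,9,13-trimethyl-6-[2-(triethylsilyloxy)propan-2-yl]cyclotetradeca-2,8-diene
Conditions: 6% Na(Hg), Na2HPO4, MeOH/THF, −20 °C
Reagents that add atoms: none
Why: Reductive desulfonylation by electron transfer from sodium amalgam under phosphate buffering cleaves the C–S bond to an allylsodium that methanol should protonate at C10 before the allyl unit rotates, keeping the Z alkene at C8=C9, while the oxirane and silyl ethers are inert to the reagent at −20 °C.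

**Step 19**
Reactants: 25 (1R,2E,6R,8Z,12R,13R)-1-(tert-butyldimethylsilyloxy)-12,13-epoxy-3,9,13-trimethyl-6-[2-(triethylsilyloxy)propan-2-yl]cyclotetradeca-2,8-diene
Product: 26 (1R,2E,6R,8Z,12R,13R)-12,13-epoxy-6-(2-hydroxypropan-2-yl)-3,9,13-trimethylcyclotetradeca-2,8-dien-1-ol
Conditions: Bu4NF, THF, rt to 40 °C
Reagents that add atoms: none
Why: Fluoride-induced desilylation (Si–F bond formation) removes the secondary TBS and the tertiary TES ether without opening the oxirane.

**Step 20**
Reactants: 26 (1R,2E,6R,8Z,12R,13R)-12,13-epoxy-6-(2-hydroxypropan-2-yl)-3,9,13-trimethylcyclotetradeca-2,8-dien-1-ol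
Product: 27 (1R,2E,6R,8Z,12R,13R)-1-acetoxy-6-(2-acetoxypropan-2-yl)-12,13-epoxy-3,9,13-trimethylcyclotetradeca-2,8-diene (target)
Conditions: Ac2O, Et3N, 4-(dimethylamino)pyridine (1 equiv), CH2Cl2, rt to 35 °C
Reagents that add atoms: acetic anhydride, CC(=O)OC(C)=O
Why: Acylation catalysed by 4-(dimethylamino)pyridine (Steglich conditions) acetylates the secondary allylic alcohol and, more slowly, the tertiary alcohol under basic conditions that ionise neither the oxirane nor the allylic C1–O bond.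

**Compound list**
1 | (R)-α-terpineol | CC1=CC[C@@H](CC1)C(C)(C)O | starting material
2 | triethyl({2-[(1R)-4-methylcyclohex-3-en-1-yl]propan-2-yl}oxy)silane | CC1=CC[C@@H](CC1)C(C)(C)O[Si](CC)(CC)CC | intermediate
3 | ozonide of 2, (4R)-1-methyl-4-[2-(triethylsilyloxy)propan-2-yl]-7,8,9-trioxabicyclo[4.2.1]nonane, acetal carbons as a mixture, not isolated | CC12OOC(O1)C[C@H](C(C)(C)O[Si](CC)(CC)CC)CC2 | intermediate
4 | (3R)-6-oxo-3-[2-(triethylsilyloxy)propan-2-yl]heptanal | O=CC[C@H](C(C)(C)O[Si](CC)(CC)CC)CCC(C)=O | intermediate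
5 | ethyl 2-[bis(2,2,2-trifluoroethoxy)phosphoryl]propanoate | CCOC(=O)C(C)P(=O)(OCC(F)(F)F)OCC(F)(F)F | starting material
6 | ethyl (2Z,5R)-2-methyl-8-oxo-5-[2-(triethylsilyloxy)propan-2-yl]non-2-enoate | CCOC(=O)/C(C)=C\C[C@H](C(C)(C)O[Si](CC)(CC)CC)CCC(C)=O | intermediate
7 | diethyl {2-[methoxy(methyl)amino]-2-oxoethyl}phosphonate | CCOP(=O)(CC(=O)N(C)OC)OCC | starting material
8 | ethyl (2Z,5R,8E)-10-[methoxy(methyl)amino]-2,8-dimethyl-10-oxo-5-[2-(triethylsilyloxy)propan-2-yl]deca-2,8-dienoate | CCOC(=O)/C(C)=C\C[C@H](C(C)(C)O[Si](CC)(CC)CC)CC/C(C)=C/C(=O)N(C)OC | intermediate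
9 | (2E,6R,8Z)-10-hydroxy-3,9-dimethyl-6-[2-(triethylsilyloxy)propan-2-yl]deca-2,8-dienal | OC/C(C)=C\C[C@H](C(C)(C)O[Si](CC)(CC)CC)CC/C(C)=C/C=O | intermediate
10 | (2E,6R,8Z)-10-chloro-3,9-dimethyl-6-[2-(triethylsilyloxy)propan-2-yl]deca-2,8-dienal | ClC/C(C)=C\C[C@H](C(C)(C)O[Si](CC)(CC)CC)CC/C(C)=C/C=O | intermediate
11 | sodium benzenesulfinate | [Na+].[O-]S(=O)c1ccccc1 | starting material
12 | (2E,6R,8Z)-3,9-dimethyl-10-(phenylsulfonyl)-6-[2-(triethylsilyloxy)propan-2-yl]deca-2,8-dienal | O=S(=O)(c1ccccc1)C/C(C)=C\C[C@H](C(C)(C)O[Si](CC)(CC)CC)CC/C(C)=C/C=O | intermediate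
13 | methyl acetoacetate | COC(=O)CC(C)=O | starting material
14 | methyl 3-(trimethylsilyloxy)but-2-enoate | COC(=O)C=C(C)O[Si](C)(C)C | intermediate
15 | 1-methoxy-1,3-bis(trimethylsilyloxy)buta-1,3-diene | COC(O[Si](C)(C)C)=CC(=C)O[Si](C)(C)C | intermediate
16 | methyl (5R,6E,10R,12Z)-7,13-dimethyl-14-(phenylsulfonyl)-10-[2-(triethylsilyloxy)propan-2-yl]-3,5-bis(trimethylsilyloxy)tetradeca-2,6,12-trienoate, not isolated | O=S(=O)(c1ccccc1)C/C(C)=C\C[C@H](C(C)(C)O[Si](CC)(CC)CC)CC/C(C)=C/[C@H](O[Si](C)(C)C)CC(O[Si](C)(C)C)=CC(=O)OC | intermediate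
17 | methyl (5R,6E,10R,12Z)-5-hydroxy-7,13-dimethyl-3-oxo-14-(phenylsulfonyl)-10-[2-(triethylsilyloxy)propan-2-yl]tetradeca-6,12-dienoate | O=S(=O)(c1ccccc1)C/C(C)=C\C[C@H](C(C)(C)O[Si](CC)(CC)CC)CC/C(C)=C/[C@H](O)CC(=O)CC(=O)OC | intermediate
18 | methyl (5R,6E,10R,12Z)-5-(tert-butyldimethylsilyloxy)-7,13-dimethyl-3-oxo-14-(phenylsulfonyl)-10-[2-(triethylsilyloxy)propan-2-yl]tetradeca-6,12-dienoate | O=S(=O)(c1ccccc1)C/C(C)=C\C[C@H](C(C)(C)O[Si](CC)(CC)CC)CC/C(C)=C/[C@H](O[Si](C)(C)C(C)(C)C)CC(=O)CC(=O)OC | intermediate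
19 | methyl (2Z,5R,6E,10R,12Z)-5-(tert-butyldimethylsilyloxy)-3-(diethoxyphosphoryloxy)-7,13-dimethyl-14-(phenylsulfonyl)-10-[2-(triethylsilyloxy)propan-2-yl]tetradeca-2,6,12-trienoate | O=S(=O)(c1ccccc1)C/C(C)=C\C[C@H](C(C)(C)O[Si](CC)(CC)CC)CC/C(C)=C/[C@H](O[Si](C)(C)C(C)(C)C)C/C(OP(=O)(OCC)OCC)=C/C(=O)OC | intermediate
20 | methyl (2E,5R,6E,10R,12Z)-5-(tert-butyldimethylsilyloxy)-3,7,13-trimethyl-14-(phenylsulfonyl)-10-[2-(triethylsilyloxy)propan-2-yl]tetradeca-2,6,12-trienoate | O=S(=O)(c1ccccc1)C/C(C)=C\C[C@H](C(C)(C)O[Si](CC)(CC)CC)CC/C(C)=C/[C@H](O[Si](C)(C)C(C)(C)C)C/C(C)=C/C(=O)OC | intermediate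
21 | (2E,5R,6E,10R,12Z)-5-(tert-butyldimethylsilyloxy)-3,7,13-trimethyl-14-(phenylsulfonyl)-10-[2-(triethylsilyloxy)propan-2-yl]tetradeca-2,6,12-trien-1-ol | O=S(=O)(c1ccccc1)C/C(C)=C\C[C@H](C(C)(C)O[Si](CC)(CC)CC)CC/C(C)=C/[C@H](O[Si](C)(C)C(C)(C)C)C/C(C)=C/CO | intermediate
22 | {(2R,3R)-3-[(2R,3E,7R,9Z)-2-(tert-butyldimethylsilyloxy)-4,10-dimethyl-11-(phenylsulfonyl)-7-[2-(triethylsilyloxy)propan-2-yl]undeca-3,9-dien-1-yl]-3-methyloxiran-2-yl}methanol | O=S(=O)(c1ccccc1)C/C(C)=C\C[C@H](C(C)(C)O[Si](CC)(CC)CC)CC/C(C)=C/[C@H](O[Si](C)(C)C(C)(C)C)C[C@@]2(C)O[C@@H]2CO | intermediate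
23 | (2S,3R)-3-[(2R,3E,7R,9Z)-2-(tert-butyldimethylsilyloxy)-4,10-dimethyl-11-(phenylsulfonyl)-7-[2-(triethylsilyloxy)propan-2-yl]undeca-3,9-dien-1-yl]-2-(iodomethyl)-3-methyloxirane | O=S(=O)(c1ccccc1)C/C(C)=C\C[C@H](C(C)(C)O[Si](CC)(CC)CC)CC/C(C)=C/[C@H](O[Si](C)(C)C(C)(C)C)C[C@@]2(C)O[C@@H]2CI | intermediate
24 | (1R,2E,6R,8Z,12R,13R)-1-(tert-butyldimethylsilyloxy)-12,13-epoxy-3,9,13-trimethyl-10-(phenylsulfonyl)-6-[2-(triethylsilyloxy)propan-2-yl]cyclotetradeca-2,8-diene, C10 epimers | CC(C)(C)[Si](C)(C)O[C@H]1/C=C(\C)CC[C@@H](C(C)(C)O[Si](CC)(CC)CC)C/C=C(/C)C(S(=O)(=O)c2ccccc2)C[C@H]3O[C@]3(C)C1 | intermediate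
25 | (1R,2E,6R,8Z,12R,13R)-1-(tert-butyldimethylsilyloxy)-12,13-epoxy-3,9,13-trimethyl-6-[2-(triethylsilyloxy)propan-2-yl]cyclotetradeca-2,8-diene | CC(C)(C)[Si](C)(C)O[C@H]1/C=C(\C)CC[C@@H](C(C)(C)O[Si](CC)(CC)CC)C/C=C(/C)CC[C@H]2O[C@]2(C)C1 | intermediate
26 | (1R,2E,6R,8Z,12R,13R)-12,13-epoxy-6-(2-hydroxypropan-2-yl)-3,9,13-trimethylcyclotetradeca-2,8-dien-1-ol | O[C@H]1/C=C(\C)CC[C@@H](C(C)(C)O)C/C=C(/C)CC[C@H]2O[C@]2(C)C1 | intermediate
27 | (1R,2E,6R,8Z,12R,13R)-1-acetoxy-6-(2-acetoxypropan-2-yl)-12,13-epoxy-3,9,13-trimethylcyclotetradeca-2,8-diene | CC(=O)O[C@H]1/C=C(\C)CC[C@@H](C(C)(C)OC(C)=O)C/C=C(/C)CC[C@H]2O[C@]2(C)C1 | target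

**Step count**
Total: 20 steps. Longest linear sequence: 18 steps (steps 1–7 and 10–20 from (R)-α-terpineol); steps 8 and 9 are a two-step side branch.

**Steps most likely to fail**

Step 17. Ring closure may be outrun by intermolecular alkylation, or the oxirane may be opened, either by the first carbanion at C12 or, after a second deprotonation of the product at C10, in a cyclopropane-forming attack. The fallback introduces the oxirane after ring closure and sets out from 21. CBr4 and PPh3 in CH2Cl2 at 0 °C convert 21 into the allylic bromide F1. LiN(SiMe3)2 in dilute THF then closes the same C10–C11 bond by the long-established sulfone/allylic bromide macrocyclisation to the macrocyclic triene sulfone F2. Epoxidation with the D-fructose-derived Shi ketone and KHSO5 under K2CO3 buffering should take the C12=C13 alkene, the only one not deactivated by an allylic sulfonyl or silyloxy group, and should give the (12R,13R)-oxirane under reagent control. The route is rejoined at 24.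

Step 18. The position and geometry of the C8=C9 alkene may be lost, because the allyl anion formed on C–S cleavage has two secondary termini and can be protonated at C8 as well as at C10, and it may rotate before protonation. The fallback sets out from 24 and replaces electron transfer by hydride substitution through a π-allyl complex of palladium: Pd(PPh3)4 (a complex of zerovalent palladium) with NaBH4, a hydride source that does not open oxiranes, in THF/iPrOH. No free allyl anion is formed and hydride is delivered from the metal, and the route is rejoined at 25. Which allyl terminus receives hydride would have to be established by experiment in this case too.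

Step 10. Facial selectivity may be poor, since β,β-disubstituted enals are a less tested substrate class for this catalyst, and the allylic C1 hydroxyl may be lost by ionisation during desilylation. The fallback sets out from 12 and uses reagent-controlled allylboration. B-allyldiisopinocampheylborane made from (−)-α-pinene is the enantiomer that should convert aryl and alkenyl aldehydes into (R)-carbinols; after oxidative work-up it should give the homoallylic alcohol F3. Silylation (TBSCl, imidazole) gives the TBS ether F4. Wacker oxidation (PdCl2, CuCl, O2, DMF/H2O) of the terminal alkene gives the methyl ketone F5. Horner–Wadsworth–Emmons olefination with triethyl phosphonoacetate and NaH gives, after removal of the minor Z isomer, the ethyl E-enoate F6. Reduction with iBu2AlH rejoins the route at 21.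

**Further compounds**
F1 | step 17 | (2E,5R,6E,10R,12Z)-1-bromo-5-(tert-butyldimethylsilyloxy)-3,7,13-trimethyl-14-(phenylsulfonyl)-10-[2-(triethylsilyloxy)propan-2-yl]tetradeca-2,6,12-triene | O=S(=O)(c1ccccc1)C/C(C)=C\C[C@H](C(C)(C)O[Si](CC)(CC)CC)CC/C(C)=C/[C@H](O[Si](C)(C)C(C)(C)C)C/C(C)=C/CBr
F2 | step 17 | (1R,2E,6R,8Z,12E)-1-(tert-butyldimethylsilyloxy)-3,9,13-trimethyl-10-(phenylsulfonyl)-6-[2-(triethylsilyloxy)propan-2-yl]cyclotetradeca-2,8,12-triene, C10 epimers | CC(C)(C)[Si](C)(C)O[C@H]1/C=C(\C)CC[C@@H](C(C)(C)O[Si](CC)(CC)CC)C/C=C(/C)C(S(=O)(=O)c2ccccc2)C/C=C(\C)C1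
F0 | step 18 | none | none
F3 | step 10 | (4R,5E,9R,11Z)-6,12-dimethyl-13-(phenylsulfonyl)-9-[2-(triethylsilyloxy)propan-2-yl]trideca-1,5,11-trien-4-ol | O=S(=O)(c1ccccc1)C/C(C)=C\C[C@H](C(C)(C)O[Si](CC)(CC)CC)CC/C(C)=C/[C@H](O)CC=C
F4 | step 10 | (4R,5E,9R,11Z)-4-(tert-butyldimethylsilyloxy)-6,12-dimethyl-13-(phenylsulfonyl)-9-[2-(triethylsilyloxy)propan-2-yl]trideca-1,5,11-triene | O=S(=O)(c1ccccc1)C/C(C)=C\C[C@H](C(C)(C)O[Si](CC)(CC)CC)CC/C(C)=C/[C@H](O[Si](C)(C)C(C)(C)C)CC=C
F5 | step 10 | (4R,5E,9R,11Z)-4-(tert-butyldimethylsilyloxy)-6,12-dimethyl-13-(phenylsulfonyl)-9-[2-(triethylsilyloxy)propan-2-yl]trideca-5,11-dien-2-one | O=S(=O)(c1ccccc1)C/C(C)=C\C[C@H](C(C)(C)O[Si](CC)(CC)CC)CC/C(C)=C/[C@H](O[Si](C)(C)C(C)(C)C)CC(C)=O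
F6 | step 10 | ethyl (2E,5R,6E,10R,12Z)-5-(tert-butyldimethylsilyloxy)-3,7,13-trimethyl-14-(phenylsulfonyl)-10-[2-(triethylsilyloxy)propan-2-yl]tetradeca-2,6,12-trienoate | O=S(=O)(c1ccccc1)C/C(C)=C\C[C@H](C(C)(C)O[Si](CC)(CC)CC)CC/C(C)=C/[C@H](O[Si](C)(C)C(C)(C)C)C/C(C)=C/C(=O)OCC
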